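## Structural features

The target is a diaryl ether. Ring A is a 1,2,4-trisubstituted benzene with one hydroxyl ortho to the ether oxygen. Ring B is a 1,2,3,5-tetrasubstituted benzene whose two catechol hydroxyls sit next to the ether oxygen. Each ring carries the same C15 chain, a (6E)-3,7,11-trimethyldodeca-1,6,10-trien-3-yl group bound through C3, para to the ether oxygen on ring A and para to the central hydroxyl on ring B. C3 of each chain is an acyclic all-carbon quaternary stereocentre bearing methyl, vinyl, aryl and a homogeranyl (4,8-dimethylnona-3,7-dienyl) group; it is R on ring A and S on ring B. The two stereocentres are not adjacent: both rings and the ether bridge lie between them, so neither can direct the other and a wrong diastereomer would be practically inseparable. Fragile groups are the catechol (oxidised in base and air), the four trisubstituted alkenes (protonation, cation–olefin cyclisation) and the two vinyl groups; the quaternary centres themselves cannot epimerise. The real difficulty is to build two benzylic quaternary centres of opposite sense, whose substituents differ little in size, without touching the other alkenes. The key step uses the fact that ring B C3 carries a methyl and a vinyl group on a benzylic carbon, which is the pattern left by adding hydrogen and vinyl across the alkene Ar(ring B)–C(=CH2)–CH2R.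

## Logic of the disconnections

20 ⇒ 19. Only the three O–Si bonds are cut; no skeletal bond changes. The phenols must be masked through all organometallic steps, and silyl ethers are the only masks that come off without acid, strong base or hydrogen, all of which the polyene or the catechol would not survive. The demand on the forward step is a fluoride source buffered so that the catechol is never left as a phenoxide.

19 ⇒ 18 + 12. The ring B C3–C2 bond is cut, and the C3 methyl is traced back to the methylene of a 1,1-disubstituted alkene. The quaternary centre and its vinyl group are thereby replaced by a flat alkene and a C2 gas, so the whole second stereocentre is one catalytic addition. 18 and 19 agree with 20 in constitution and configuration (R on ring A, S on ring B, chain alkenes E), so the skeleton needs no correction. The forward step must choose one face of the alkene under catalyst control and one alkene out of six. The silyl ethers are kept in 18 because they do not ligate a cationic metal.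

18 ⇒ 17 ⇒ 15 + 8 ⇒ 13. Three bonds are cut in turn on ring B: the C=CH2 bond (ketone methylenation), the C4–C5 bond of the chain (enolate alkylation by 8) and the acyl–CH3 bond (ester to methyl ketone through 14). This last cut is the point where the design needs completing: the ring B carbonyl arrives as an ester, which has no methyl to alkylate, so one C–C bond must be added. In return the ester keeps ring B silent while ring A is built, and that differentiation is indispensable because the two arms need antipodal catalysts. The forward steps must give mono-C-alkylation and stop the methyl addition at the ketone.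

13 ⇒ 11 + 12 ⇒ 10 ⇒ 7 + 8. The same cuts are made on ring A: the C3–C2 bond (hydrovinylation with the antipodal ligand), the C=CH2 bond and the C4–C5 bond. The gain is that both chains come from 8 and 12 only. The demand is that the ester of ring B tolerates an amide base, an ylide and a cationic nickel hydride.

7 ⇒ 6 ⇒ 5. Here only protecting groups are exchanged. Silyl ethers would not survive the carbonate-mediated ether formation, and the acetal-type masks that do survive it could be removed at the end only with acid. The exchange is therefore placed where the molecule still has no alkene, and one acid treatment must remove both acetal-type masks.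

5 ⇒ 2 + 4. The ring A C4–O bond of the diaryl ether is cut, because the acetyl group para to fluorine activates exactly this carbon for nucleophilic aromatic substitution. The molecule falls into its two rings. The forward step needs a ring B partner with a single free phenol in the right place and a ring A partner without a free phenol.

2 ⇒ 1 and 4 ⇒ 3. One cyclic orthoformate and one acetal are removed. The symmetry of 1 guarantees that bridging two neighbouring oxygens leaves the one phenol that is needed.

## Other disconnections considered

Alternative 1: The cut is made at both C3–CH3 bonds, and the two vinyl groups are then derived from C–B bonds. In the forward sense the bis(N,N-diisopropylcarbamate) A1 (ring A carbinol carbon S, ring B carbinol carbon R) would be lithiated at both benzylic positions with s-BuLi and trapped with methylboronic acid pinacol ester A2. Two 1,2-shifts of methyl from boron to carbon would give the bis(boronic ester) A3, which still needs a double vinylation and removal of three MOM groups.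
- In its favour: the configuration is transferred stereospecifically (retention on lithiation and borylation, inversion in the shift) from secondary carbinols that are easy to obtain in high enantiomeric purity by ketone reduction. The sense of each centre is therefore more predictable than in an enantioface-selective catalysis, and on this point it is the better plan. Both centres are made in one flask.
- Against it here: a twofold benzylic lithiation must go to completion on one molecule, methyl is a reluctant migrating group, and the electron-rich rings slow the deprotonation and favour reversible boronate formation, which erodes the transfer. Stoichiometric s-BuLi also forbids the ester that differentiates the arms in the chosen plan.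
- Comparison: on differentiation the two plans are equal, because the antipodal carbinols still require two reductions with opposite catalysts. In mechanism it replaces a catalytic, atom-economical C–C bond formation by stoichiometric organolithium and boron chemistry. In step count it is longer by about two operations (reduction and carbamoylation before, vinylation and acidic deprotection after), and the last of these exposes four trisubstituted alkenes to acid.

Alternative 2: The cut is made at both C3–C4 bonds, so that each chain beyond C4 arrives as a nucleophile. In the forward sense the bis(allylic phosphate) A4, with an (E)-3-arylbut-2-enyl phosphate on ring A and its (Z) isomer on ring B, would react with di(homogeranyl)zinc A5 under one chiral copper catalyst in two SN2' substitutions to give the tris(MOM) ether A6 of the target.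
- In its favour: the opposite configurations are encoded in alkene geometry, so one ligand hand suffices and both centres and both vinyl groups appear in a single operation. The chains are introduced late and never meet a metal hydride. On convergence and on the use of a single catalyst it is the better plan.
- Against it here: the (Z)-configured β-aryl allylic phosphate is the less stable and less accessible isomer, and any wrong alkene geometry becomes a diastereomer that cannot be removed. (Z) substrates usually respond less well to such catalysts. A5 must be prepared in several steps from a homogeranyl halide and used in excess.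
- Comparison: both plans rely on catalyst control, here on γ-attack of an alkylcopper species instead of hydride addition and ethylene insertion. Regioselectivity (SN2' against SN2) is an extra issue that the chosen plan does not have. In step count the two geometry-defined phosphates and the zinc reagent make it longer, and the final deprotection is again acidic.

Alternative 3: The cut is made at the bond between ring B and C3. In the forward sense geranylacetone A7 would be reduced to the (R)-alcohol and esterified to the 2,4,6-triisopropylbenzoate A8. Lithiation of A8 at the carbinol carbon and addition to the ring B neopentyl glycol boronate A9, which already carries the ring A chain, would be followed by a 1,2-shift of the aryl group from boron to carbon to give the tertiary boronic ester A10. Vinylation at boron would complete the centre.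
- In its favour: it is the most convergent way to the chain, since all chain carbons except the vinyl group come from one commercial ketone. Aryl is a good migrating group and the configuration is transferred stereospecifically, so no face selection is needed. On convergence and predictability it is the equal or the better of the chosen plan.
- Against it here: deprotonation of a secondary dialkyl benzoate without a stabilising group is slow, and the tertiary organolithium keeps its configuration only in a narrow temperature window. The boronate complex is very hindered. Ring B must carry boron, which removes the acyl group that activates the ether-forming substitution and differentiates the arms, so the diaryl ether would need a copper-mediated coupling. A vinylation with iodine and methoxide and an acidic deprotection follow.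
- Comparison: it is a stoichiometric, stereospecific 1,2-metallate rearrangement against a catalytic, stereoselective insertion. Per arm it needs about four operations (reduction, esterification, lithiation–borylation, vinylation) where the chosen plan needs three (alkylation, methylenation, hydrovinylation), and the ring A chain would need the same treatment with the antipodal alcohol.

Key step: step 12

Abbreviations: TBS = tert-butyldimethylsilyl; MOM = methoxymethyl; PA = O,O'-(1,1'-binaphthalene-2,2'-diyl) N,N-bis(1-phenylethyl)phosphoramidite.

Assumption: the sense of induction of the nickel–PA catalyst is taken from the aryl-versus-alkyl model for 2-arylalk-1-enes, so (Ra,Sc,Sc)-PA is written for the R centre and (Sa,Rc,Rc)-PA for the S centre; if calibration on a simple 2-arylalk-1-ene shows the opposite sense, the two ligand enantiomers are exchanged between steps 8 and 12 and nothing else changes.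

## Steps

Step 1
Reactants: 1 methyl gallate (methyl 3,4,5-trihydroxybenzoate)
Product: 2 methyl 2-ethoxy-7-hydroxy-1,3-benzodioxole-5-carboxylate (racemic at C2)
Conditions: HC(OEt)3, Amberlyst 15, toluene, reflux, EtOH distilled off
Reagents that add atoms: triethyl orthoformate, CCOC(OCC)OCC
Why: Acid-catalysed orthoester exchange closes a 2-ethoxy-1,3-benzodioxole on two neighbouring phenols; because 1 is symmetric, bridging the central oxygen to either flank gives the same compound and leaves exactly one free phenol beside the acetal. The orthoester carbon is a racemic stereocentre of no consequence and is lost in step 4.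

Step 2
Reactants: 3 4'-fluoro-3'-hydroxyacetophenone
Product: 4 4'-fluoro-3'-(methoxymethoxy)acetophenone
Conditions: MOMCl, i-Pr2NEt, CH2Cl2, 0 °C to rt
Reagents that add atoms: chloromethyl methyl ether, COCCl
Why: O-Alkylation of the phenol by an α-chloro ether; a free phenol ortho to fluorine would become a phenoxide in step 3, shut down the substitution and compete as a nucleophile.

Step 3
Reactants: 2 methyl 2-ethoxy-7-hydroxy-1,3-benzodioxole-5-carboxylate; 4 4'-fluoro-3'-(methoxymethoxy)acetophenone
Product: 5 methyl 7-[4-acetyl-2-(methoxymethoxy)phenoxy]-2-ethoxy-1,3-benzodioxole-5-carboxylate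
Conditions: Cs2CO3, DMSO, 90 °C
Reagents that add atoms: none
Why: Nucleophilic aromatic substitution by addition–elimination: the acetyl group para to fluorine stabilises the anionic σ-adduct, the only free phenol of 2 is the nucleophile, and both acetal-type masks are inert to carbonate. A base-induced shift of the orthoformate in 2 to the other vicinal pair would be degenerate.

Step 4
Reactants: 5 methyl 7-[4-acetyl-2-(methoxymethoxy)phenoxy]-2-ethoxy-1,3-benzodioxole-5-carboxylate
Product: 6 methyl 3-(4-acetyl-2-hydroxyphenoxy)-4,5-dihydroxybenzoate
Conditions: 2 M aq. HCl, MeOH, 50 °C, under N2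
Reagents that add atoms: none
Why: Acid hydrolysis of the acetal and of the cyclic orthoformate in one operation; strong acid is harmless here because no alkene is present yet, and methanol as cosolvent keeps the methyl ester.

Step 5
Reactants: 6 methyl 3-(4-acetyl-2-hydroxyphenoxy)-4,5-dihydroxybenzoate
Product: 7 methyl 3-[4-acetyl-2-(TBSO)phenoxy]-4,5-bis(TBSO)benzoate
Conditions: TBSCl, imidazole, DMF, rt to 40 °C, argon
Reagents that add atoms: tert-butyldimethylsilyl chloride, CC(C)(C)[Si](C)(C)Cl
Why: Imidazole-mediated silylation of all three phenols; from here on the masks are non-coordinating, stable to amide bases, ylides and Grignard reagents at low temperature, and removable with fluoride.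

Step 6
Reactants: 7 methyl 3-[4-acetyl-2-(TBSO)phenoxy]-4,5-bis(TBSO)benzoate; 8 geranyl bromide ((2E)-1-bromo-3,7-dimethylocta-2,6-diene)
Product: 10 methyl 3-{4-[(4E)-5,9-dimethyldeca-4,8-dienoyl]-2-(TBSO)phenoxy}-4,5-bis(TBSO)benzoate, via lithium enolate 9 (not isolated)
Conditions: LiN(i-Pr)2 (1.05 equiv), THF, −78 °C; then 8, DMPU, −78 to −30 °C
Reagents that add atoms: none
Why: Kinetic deprotonation of the only enolisable position (the acetyl methyl) and SN2 alkylation of the lithium enolate at the primary allylic carbon of 8, which keeps the E alkene. The benzoate has no α-hydrogen and should not be attacked by the hindered amide or the enolate at low temperature.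

Step 7
Reactants: 10 methyl 3-{4-[(4E)-5,9-dimethyldeca-4,8-dienoyl]-2-(TBSO)phenoxy}-4,5-bis(TBSO)benzoate
Product: 11 methyl 3-{4-[(5E)-6,10-dimethylundeca-1,5,9-trien-2-yl]-2-(TBSO)phenoxy}-4,5-bis(TBSO)benzoate
Conditions: Ph3PCH3Br, NaN(SiMe3)2, THF, 0 °C to rt
Reagents that add atoms: methyltriphenylphosphonium bromide, C[P+](c1ccccc1)(c1ccccc1)c1ccccc1.[Br-]
Why: Wittig methylenation; the non-stabilised ylide reacts with the aryl ketone and leaves the methyl ester and the aryl silyl ethers alone.

Step 8
Reactants: 11 methyl 3-{4-[(5E)-6,10-dimethylundeca-1,5,9-trien-2-yl]-2-(TBSO)phenoxy}-4,5-bis(TBSO)benzoate; 12 ethylene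
Product: 13 methyl 3-{4-[(3R,6E)-3,7,11-trimethyldodeca-1,6,10-trien-3-yl]-2-(TBSO)phenoxy}-4,5-bis(TBSO)benzoate
Conditions: [Ni(η3-C3H5)Br]2 (cat.), (Ra,Sc,Sc)-PA (cat.), Na[B(3,5-(CF3)2C6H3)4] (cat.), C2H4 (1 atm), CH2Cl2, −70 to −20 °C
Reagents that add atoms: none
Why: Nickel-catalysed asymmetric hydrovinylation of an α-alkylvinylarene, by the mechanism described in step 12 (Markovnikov addition of a cationic nickel hydride, ethylene insertion at the benzylic carbon, β-hydride elimination). The ring A C3 stereocentre (R) is set by the (Ra,Sc,Sc) ligand through enantioface selection; the ester is a weak donor and should be tolerated, and only this alkene can give an η3-benzyl intermediate.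

Step 9
Reactants: 13 methyl 3-{4-[(3R,6E)-3,7,11-trimethyldodeca-1,6,10-trien-3-yl]-2-(TBSO)phenoxy}-4,5-bis(TBSO)benzoate
Product: 15 1-[3,4-bis(TBSO)-5-{2-(TBSO)-4-[(3R,6E)-3,7,11-trimethyldodeca-1,6,10-trien-3-yl]phenoxy}phenyl]ethan-1-one, via Weinreb amide 14 (not isolated)
Conditions: MeNHOMe·HCl, i-PrMgCl, THF, −20 °C; then MeMgBr, 0 °C; aq. NH4Cl
Reagents that add atoms: methylmagnesium bromide, C[Mg]Br
Why: Aminolysis of the ester by the magnesium amide gives the N-methoxy-N-methylamide, and the Grignard adduct of that amide is a stable magnesium chelate that collapses to the methyl ketone only on work-up, so no tertiary alcohol should form. Alkenes, the quaternary centre and the aryl silyl ethers are inert at these temperatures.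

Step 10
Reactants: 15 1-[3,4-bis(TBSO)-5-{2-(TBSO)-4-[(3R,6E)-3,7,11-trimethyldodeca-1,6,10-trien-3-yl]phenoxy}phenyl]ethan-1-one; 8 geranyl bromide
Product: 17 (4E)-1-[3,4-bis(TBSO)-5-{2-(TBSO)-4-[(3R,6E)-3,7,11-trimethyldodeca-1,6,10-trien-3-yl]phenoxy}phenyl]-5,9-dimethyldeca-4,8-dien-1-one, via lithium enolate 16 (not isolated)
Conditions: LiN(i-Pr)2 (1.05 equiv), THF, −78 °C; then 8, DMPU, −78 to −30 °C
Reagents that add atoms: none
Why: Enolate alkylation as in step 6, now without any competing electrophile in the molecule; the ring A centre has no acidic hydrogen and cannot epimerise.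

Step 11
Reactants: 17 (4E)-1-[3,4-bis(TBSO)-5-{2-(TBSO)-4-[(3R,6E)-3,7,11-trimethyldodeca-1,6,10-trien-3-yl]phenoxy}phenyl]-5,9-dimethyldeca-4,8-dien-1-one
Product: 18 1,2-bis(TBSO)-5-[(5E)-6,10-dimethylundeca-1,5,9-trien-2-yl]-3-{2-(TBSO)-4-[(3R,6E)-3,7,11-trimethyldodeca-1,6,10-trien-3-yl]phenoxy}benzene (ring B α-homogeranylstyrene)
Conditions: Ph3PCH3Br, NaN(SiMe3)2, THF, 0 °C to rt
Reagents that add atoms: methyltriphenylphosphonium bromide, C[P+](c1ccccc1)(c1ccccc1)c1ccccc1.[Br-]
Why: Wittig methylenation as in step 7 gives the 1,1-disubstituted styrene needed for the key step; no stereocentre is touched.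

Step 12
Reactants: 18 1,2-bis(TBSO)-5-[(5E)-6,10-dimethylundeca-1,5,9-trien-2-yl]-3-{2-(TBSO)-4-[(3R,6E)-3,7,11-trimethyldodeca-1,6,10-trien-3-yl]phenoxy}benzene; 12 ethylene
Product: 19 1,2-bis(TBSO)-3-{2-(TBSO)-4-[(3R,6E)-3,7,11-trimethyldodeca-1,6,10-trien-3-yl]phenoxy}-5-[(3S,6E)-3,7,11-trimethyldodeca-1,6,10-trien-3-yl]benzene (tris-TBS ether of the target)
Conditions: [Ni(η3-C3H5)Br]2 (cat.), (Sa,Rc,Rc)-PA (cat.), Na[B(3,5-(CF3)2C6H3)4] (cat.), C2H4 (1 atm), CH2Cl2, −70 to −20 °C
Reagents that add atoms: none
Why: This is a nickel-catalysed asymmetric hydrovinylation of an α-alkylvinylarene, a known way to benzylic all-carbon quaternary centres. Halide abstraction from the allylnickel bromide by the borate salt and loss of the allyl group with ethylene give a cationic divalent nickel hydride carrying one phosphoramidite. The hydride adds to the ring B 1,1-disubstituted alkene of 18 in the Markovnikov sense, turning the methylene into the C3 methyl and giving a tertiary η3-benzyl nickel species; ethylene then inserts into the benzylic C3–Ni bond and β-hydride elimination releases the vinyl group of 19 and regenerates the hydride. No ring is formed. The new C3 stereocentre (S) is set by the catalyst alone: the (Sa,Rc,Rc) ligand, antipodal to that of step 8, selects one face of the alkene by telling the flat aryl group from the homogeranyl chain, and the R centre on ring A is too remote to match or mismatch. The step must pick one of six alkenes, which the substrate secures because only the aryl-conjugated alkene can form a stabilised η3-benzyl complex, the ring A vinyl group is shielded by its quaternary neighbour and the chain alkenes are trisubstituted and bind poorly; low temperature and an ethylene atmosphere should keep insertion ahead of isomerisation of 18 to the internal styrene. The bulky silyl ethers do not ligate the cationic metal, and 19 cannot isomerise because C3 carries no hydrogen.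

Step 13
Reactants: 19 tris-TBS ether of the target
Product: 20 5-[(3S,6E)-3,7,11-trimethyldodeca-1,6,10-trien-3-yl]-3-{2-hydroxy-4-[(3R,6E)-3,7,11-trimethyldodeca-1,6,10-trien-3-yl]phenoxy}benzene-1,2-diol (CNP0230356.1)
Conditions: Bu4NF, AcOH (1:1), THF, 0 °C, argon
Reagents that add atoms: none
Why: Fluoride cleaves the three aryl Si–O bonds, driven by the strong Si–F bond; acetic acid buffers the medium so that the catechol is never left as a phenoxide open to oxidation and the alkenes meet neither strong acid nor base. Both quaternary centres are untouched.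

## Compound list

1 | methyl gallate | COC(=O)c1cc(O)c(O)c(O)c1 | starting material
2 | methyl 2-ethoxy-7-hydroxy-1,3-benzodioxole-5-carboxylate (racemic at C2) | COC(=O)c1cc(O)c2OC(OCC)Oc2c1 | intermediate
3 | 4'-fluoro-3'-hydroxyacetophenone | CC(=O)c1ccc(F)c(O)c1 | starting material
4 | 4'-fluoro-3'-(methoxymethoxy)acetophenone | CC(=O)c1ccc(F)c(OCOC)c1 | intermediate
5 | methyl 7-[4-acetyl-2-(methoxymethoxy)phenoxy]-2-ethoxy-1,3-benzodioxole-5-carboxylate | CC(=O)c1ccc(Oc2cc(C(=O)OC)cc3OC(OCC)Oc23)c(OCOC)c1 | intermediate
6 | methyl 3-(4-acetyl-2-hydroxyphenoxy)-4,5-dihydroxybenzoate | CC(=O)c1ccc(Oc2cc(C(=O)OC)cc(O)c2O)c(O)c1 | intermediate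
7 | methyl 3-[4-acetyl-2-(TBSO)phenoxy]-4,5-bis(TBSO)benzoate | CC(=O)c1ccc(Oc2cc(C(=O)OC)cc(O[Si](C)(C)C(C)(C)C)c2O[Si](C)(C)C(C)(C)C)c(O[Si](C)(C)C(C)(C)C)c1 | intermediate
8 | geranyl bromide | CC(C)=CCC/C(C)=C/CBr | starting material
9 | lithium enolate of 7 (formed in the flask) | [Li]OC(=C)c1ccc(Oc2cc(C(=O)OC)cc(O[Si](C)(C)C(C)(C)C)c2O[Si](C)(C)C(C)(C)C)c(O[Si](C)(C)C(C)(C)C)c1 | intermediate
10 | methyl 3-{4-[(4E)-5,9-dimethyldeca-4,8-dienoyl]-2-(TBSO)phenoxy}-4,5-bis(TBSO)benzoate | O=C(CC/C=C(\C)CCC=C(C)C)c1ccc(Oc2cc(C(=O)OC)cc(O[Si](C)(C)C(C)(C)C)c2O[Si](C)(C)C(C)(C)C)c(O[Si](C)(C)C(C)(C)C)c1 | intermediate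
11 | methyl 3-{4-[(5E)-6,10-dimethylundeca-1,5,9-trien-2-yl]-2-(TBSO)phenoxy}-4,5-bis(TBSO)benzoate | C=C(CC/C=C(\C)CCC=C(C)C)c1ccc(Oc2cc(C(=O)OC)cc(O[Si](C)(C)C(C)(C)C)c2O[Si](C)(C)C(C)(C)C)c(O[Si](C)(C)C(C)(C)C)c1 | intermediate
12 | ethylene | C=C | starting material
13 | methyl 3-{4-[(3R,6E)-3,7,11-trimethyldodeca-1,6,10-trien-3-yl]-2-(TBSO)phenoxy}-4,5-bis(TBSO)benzoate | C=C[C@@](C)(CC/C=C(\C)CCC=C(C)C)c1ccc(Oc2cc(C(=O)OC)cc(O[Si](C)(C)C(C)(C)C)c2O[Si](C)(C)C(C)(C)C)c(O[Si](C)(C)C(C)(C)C)c1 | intermediate
14 | N-methoxy-N-methylamide of the acid of 13 (formed in the flask) | C=C[C@@](C)(CC/C=C(\C)CCC=C(C)C)c1ccc(Oc2cc(C(=O)N(C)OC)cc(O[Si](C)(C)C(C)(C)C)c2O[Si](C)(C)C(C)(C)C)c(O[Si](C)(C)C(C)(C)C)c1 | intermediate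
15 | 1-[3,4-bis(TBSO)-5-{2-(TBSO)-4-[(3R,6E)-3,7,11-trimethyldodeca-1,6,10-trien-3-yl]phenoxy}phenyl]ethan-1-one | C=C[C@@](C)(CC/C=C(\C)CCC=C(C)C)c1ccc(Oc2cc(C(C)=O)cc(O[Si](C)(C)C(C)(C)C)c2O[Si](C)(C)C(C)(C)C)c(O[Si](C)(C)C(C)(C)C)c1 | intermediate
16 | lithium enolate of 15 (formed in the flask) | C=C[C@@](C)(CC/C=C(\C)CCC=C(C)C)c1ccc(Oc2cc(C(=C)O[Li])cc(O[Si](C)(C)C(C)(C)C)c2O[Si](C)(C)C(C)(C)C)c(O[Si](C)(C)C(C)(C)C)c1 | intermediate
17 | (4E)-1-[3,4-bis(TBSO)-5-{2-(TBSO)-4-[(3R,6E)-3,7,11-trimethyldodeca-1,6,10-trien-3-yl]phenoxy}phenyl]-5,9-dimethyldeca-4,8-dien-1-one | C=C[C@@](C)(CC/C=C(\C)CCC=C(C)C)c1ccc(Oc2cc(C(=O)CC/C=C(\C)CCC=C(C)C)cc(O[Si](C)(C)C(C)(C)C)c2O[Si](C)(C)C(C)(C)C)c(O[Si](C)(C)C(C)(C)C)c1 | intermediate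
18 | ring B α-homogeranylstyrene, tris-TBS ether, (R)-chain on ring A | C=C[C@@](C)(CC/C=C(\C)CCC=C(C)C)c1ccc(Oc2cc(C(=C)CC/C=C(\C)CCC=C(C)C)cc(O[Si](C)(C)C(C)(C)C)c2O[Si](C)(C)C(C)(C)C)c(O[Si](C)(C)C(C)(C)C)c1 | intermediate
19 | tris-TBS ether of the target (ring A 3R, ring B 3S) | C=C[C@@](C)(CC/C=C(\C)CCC=C(C)C)c1ccc(Oc2cc([C@](C)(C=C)CC/C=C(\C)CCC=C(C)C)cc(O[Si](C)(C)C(C)(C)C)c2O[Si](C)(C)C(C)(C)C)c(O[Si](C)(C)C(C)(C)C)c1 | intermediate
20 | 5-[(3S,6E)-3,7,11-trimethyldodeca-1,6,10-trien-3-yl]-3-{2-hydroxy-4-[(3R,6E)-3,7,11-trimethyldodeca-1,6,10-trien-3-yl]phenoxy}benzene-1,2-diol | C=C[C@@](C)(CC/C=C(\C)CCC=C(C)C)c1ccc(Oc2cc([C@](C)(C=C)CC/C=C(\C)CCC=C(C)C)cc(O)c2O)c(O)c1 | target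

## Step count and least certain steps

Total step count: 13 steps. Longest linear sequence: 12 steps (steps 1 and 3 to 13, from 1 to 20); step 2 is a one-step branch.

Step 12 (key step). Three processes may spoil it.
- Isomerisation: the nickel hydride may isomerise the 1,1-disubstituted alkene to the internal trisubstituted styrene, which no longer inserts; this is favoured when ethylene insertion into the congested tertiary benzyl–nickel bond is slow.
- Incomplete enantioface selection: the catalyst must tell an aryl group from a long alkyl chain, and any leakage gives a diastereomer that cannot be removed because the two centres are remote.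
- Diversion of the hydride by the ring A vinyl group or the chain alkenes.

The fallback sets out from 17 and returns at 19, and it replaces face selection by stereospecific transfer. Asymmetric transfer hydrogenation of 17 with RuCl[(R,R)-TsDPEN](p-cymene) in HCO2H–Et3N should give the (R)-configured benzylic alcohol F1 without touching the isolated alkenes. Carbamoylation (i-Pr2NCOCl, Et3N, CH2Cl2, reflux) gives the N,N-diisopropylcarbamate F2. Lithiation at the benzylic carbon with s-BuLi (Et2O, −78 °C), borylation with methylboronic acid pinacol ester and a 1,2-shift of methyl promoted by MgBr2 in MeOH should give the (S)-configured tertiary pinacol boronic ester F3 (retention in the first two events, inversion in the third). Zweifel olefination (CH2=CHMgBr, then I2, then NaOMe, −78 °C) replaces boron by vinyl with retention and gives 19. Any aryl silyl ether lost to methoxide is restored under the conditions of step 5 before re-entry.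

Step 8. The same processes as in step 12 may occur. In addition, the ester carbonyl may occupy the cationic nickel and slow insertion, which leaves more time for isomerisation and lowers face selection.

The fallback sets out from 11 and returns at 13, and it takes stereocontrol away from the catalyst. Hydrovinylation with racemic PA, chosen for turnover only, should give 13 together with its (S)-enantiomer F4. Because the compound has a single stereocentre at this stage, the two can be separated by preparative chromatography on a chiral stationary phase. F4 is discarded; this costs half of the material, but at an early stage.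

Step 6. Proton exchange between the product ketone and unreacted enolate may lead to double alkylation, and on warming the enolate may attack the ring B ester of another molecule in a crossed Claisen condensation.

The fallback sets out from 4 and returns at 10, and it moves the alkylation to a stage without ester or silyl ethers. Compound 4 is deprotonated with LiN(i-Pr)2 to the lithium enolate F5 and alkylated with 8, the ketone being used in excess, to give the fluoro ketone F6 ((4E)-1-[4-fluoro-3-(methoxymethoxy)phenyl]-5,9-dimethyldeca-4,8-dien-1-one). Substitution of fluoride in F6 by 2 (Cs2CO3, DMSO, 90 °C) gives the chain-bearing diaryl ether F7. Brief hydrolysis (1 M aq. HCl–MeOH, rt) gives the chain-bearing triol F8, and silylation as in step 5 gives 10. The weak point of this fallback is the exposure of the two chain alkenes to dilute acid.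

Step 9. Amide formation may stay incomplete, so that the Grignard reagent meets free ester and adds twice, or the magnesium reagents may attack an aryl silyl ether.

The fallback sets out from 13 and returns at 17, so it also replaces step 10 and its risk of over-alkylation. Addition of LiCH2SO2Ph (from PhSO2CH3 and n-BuLi, 2.2 equiv, THF, −78 to 0 °C) gives the β-keto sulfone F9, whose acidity stops the reaction at the ketone stage. C-Alkylation with 8 (DBU, toluene, rt) gives the α-geranyl β-keto sulfone F10, a mixture of epimers at the sulfonyl carbon that is of no consequence. Reductive desulfonylation with SmI2 (THF–MeOH, −78 °C) gives 17.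

Step 3. The substitution may be sluggish, because the alkoxy group ortho to fluorine donates into the carbon under attack and the phenoxide of 2 is hindered and weakly nucleophilic. Prolonged heating then invites aldol self-condensation of the acetyl group or loss of the ester.

The fallback sets out from 2 and returns at 5, and it replaces the addition–elimination by a copper-mediated coupling. Commercial 4'-bromo-3'-hydroxyacetophenone F11 is converted as in step 2 into its MOM ether F12. F12 is then joined to 2 in an Ullmann ether synthesis (CuI, N,N-dimethylglycine, Cs2CO3, dioxane, 90 °C) to give 5.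

## Further compounds

F1 | step 12 | (R)-benzylic alcohol from 17 (ring B CH(OH), ring A chain 3R) | C=C[C@@](C)(CC/C=C(\C)CCC=C(C)C)c1ccc(Oc2cc([C@H](O)CC/C=C(\C)CCC=C(C)C)cc(O[Si](C)(C)C(C)(C)C)c2O[Si](C)(C)C(C)(C)C)c(O[Si](C)(C)C(C)(C)C)c1
F2 | step 12 | N,N-diisopropylcarbamate of F1 (R at the carbinol carbon) | C=C[C@@](C)(CC/C=C(\C)CCC=C(C)C)c1ccc(Oc2cc([C@H](OC(=O)N(C(C)C)C(C)C)CC/C=C(\C)CCC=C(C)C)cc(O[Si](C)(C)C(C)(C)C)c2O[Si](C)(C)C(C)(C)C)c(O[Si](C)(C)C(C)(C)C)c1
F3 | step 12 | ring B tertiary pinacol boronic ester (S at the boron-bearing carbon) | C=C[C@@](C)(CC/C=C(\C)CCC=C(C)C)c1ccc(Oc2cc([C@](C)(B3OC(C)(C)C(C)(C)O3)CC/C=C(\C)CCC=C(C)C)cc(O[Si](C)(C)C(C)(C)C)c2O[Si](C)(C)C(C)(C)C)c(O[Si](C)(C)C(C)(C)C)c1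
F4 | step 8 | (S)-enantiomer of 13 | C=C[C@](C)(CC/C=C(\C)CCC=C(C)C)c1ccc(Oc2cc(C(=O)OC)cc(O[Si](C)(C)C(C)(C)C)c2O[Si](C)(C)C(C)(C)C)c(O[Si](C)(C)C(C)(C)C)c1
F5 | step 6 | lithium enolate of 4 | [Li]OC(=C)c1ccc(F)c(OCOC)c1
F6 | step 6 | (4E)-1-[4-fluoro-3-(methoxymethoxy)phenyl]-5,9-dimethyldeca-4,8-dien-1-one | O=C(CC/C=C(\C)CCC=C(C)C)c1ccc(F)c(OCOC)c1
F7 | step 6 | methyl 7-{4-[(4E)-5,9-dimethyldeca-4,8-dienoyl]-2-(methoxymethoxy)phenoxy}-2-ethoxy-1,3-benzodioxole-5-carboxylate | O=C(CC/C=C(\C)CCC=C(C)C)c1ccc(Oc2cc(C(=O)OC)cc3OC(OCC)Oc23)c(OCOC)c1
F8 | step 6 | methyl 3-{4-[(4E)-5,9-dimethyldeca-4,8-dienoyl]-2-hydroxyphenoxy}-4,5-dihydroxybenzoate | O=C(CC/C=C(\C)CCC=C(C)C)c1ccc(Oc2cc(C(=O)OC)cc(O)c2O)c(O)c1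
F9 | step 9 | ring B β-keto sulfone (phenylsulfonylmethyl ketone) from 13 | C=C[C@@](C)(CC/C=C(\C)CCC=C(C)C)c1ccc(Oc2cc(C(=O)CS(=O)(=O)c3ccccc3)cc(O[Si](C)(C)C(C)(C)C)c2O[Si](C)(C)C(C)(C)C)c(O[Si](C)(C)C(C)(C)C)c1
F10 | step 9 | α-geranyl β-keto sulfone (epimers at the sulfonyl carbon) | C=C[C@@](C)(CC/C=C(\C)CCC=C(C)C)c1ccc(Oc2cc(C(=O)C(C/C=C(\C)CCC=C(C)C)S(=O)(=O)c3ccccc3)cc(O[Si](C)(C)C(C)(C)C)c2O[Si](C)(C)C(C)(C)C)c(O[Si](C)(C)C(C)(C)C)c1
F11 | step 3 | 4'-bromo-3'-hydroxyacetophenone | CC(=O)c1ccc(Br)c(O)c1
F12 | step 3 | 4'-bromo-3'-(methoxymethoxy)acetophenone | CC(=O)c1ccc(Br)c(OCOC)c1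
A1 | alternative 1 | bis(N,N-diisopropylcarbamate) of the two benzylic homogeranyl carbinols (ring A S, ring B R), tris-MOM | CC(C)N(C(C)C)C(=O)O[C@@H](CC/C=C(\C)CCC=C(C)C)c1ccc(Oc2cc([C@H](OC(=O)N(C(C)C)C(C)C)CC/C=C(\C)CCC=C(C)C)cc(OCOC)c2OCOC)c(OCOC)c1
A2 | alternative 1 | methylboronic acid pinacol ester | CB1OC(C)(C)C(C)(C)O1
A3 | alternative 1 | bis(tertiary pinacol boronic ester) with both quaternary centres set, tris-MOM | CC1(C)OB(OC1(C)C)[C@@](C)(CC/C=C(\C)CCC=C(C)C)c2ccc(Oc3cc([C@](C)(B4OC(C)(C)C(C)(C)O4)CC/C=C(\C)CCC=C(C)C)cc(OCOC)c3OCOC)c(OCOC)c2
A4 | alternative 2 | bis(diethyl phosphate) with the (E)-3-arylbut-2-enyl arm on ring A and the (Z) arm on ring B, tris-MOM | C/C(=C\COP(=O)(OCC)OCC)c1ccc(Oc2cc(/C(C)=C\COP(=O)(OCC)OCC)cc(OCOC)c2OCOC)c(OCOC)c1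
A5 | alternative 2 | di(homogeranyl)zinc, bis[(3E)-4,8-dimethylnona-3,7-dien-1-yl]zinc | CC(C)=CCC/C(C)=C/CC[Zn]CC/C=C(\C)CCC=C(C)C
A6 | alternative 2 | tris(methoxymethyl) ether of the target | C=C[C@@](C)(CC/C=C(\C)CCC=C(C)C)c1ccc(Oc2cc([C@](C)(C=C)CC/C=C(\C)CCC=C(C)C)cc(OCOC)c2OCOC)c(OCOC)c1
A7 | alternative 3 | geranylacetone | CC(=O)CC/C=C(\C)CCC=C(C)C
A8 | alternative 3 | (2R,5E)-6,10-dimethylundeca-5,9-dien-2-yl 2,4,6-triisopropylbenzoate | C[C@@H](OC(=O)c1c(C(C)C)cc(C(C)C)cc1C(C)C)CC/C=C(\C)CCC=C(C)C
A9 | alternative 3 | ring B neopentyl glycol boronate of the tris-MOM diaryl ether with the (R)-chain on ring A | C=C[C@@](C)(CC/C=C(\C)CCC=C(C)C)c1ccc(Oc2cc(B3OCC(C)(C)CO3)cc(OCOC)c2OCOC)c(OCOC)c1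
A10 | alternative 3 | ring B tertiary neopentyl glycol boronic ester with the aryl–C3 bond set | C=C[C@@](C)(CC/C=C(\C)CCC=C(C)C)c1ccc(Oc2cc([C@](C)(B3OCC(C)(C)CO3)CC/C=C(\C)CCC=C(C)C)cc(OCOC)c2OCOC)c(OCOC)c1
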